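**Plan**

- Retrosynthesis: the C3 formyl group is taken back to a methyl ester and the two phenols to a silyl ether (C2) and a benzyl ether (C7). Ring A is then opened at C1–C2, after water is added back across C1/C2.
- Enabling feature: C1 of the naphthalene carries ring C and sits between C8a and the oxygenated C2. A ring B aryl ketone (future C1, already bearing ring C) with an ortho CH2 (future C4) bound to a silyloxyacrylate (C3 with the ester, C2 with the oxygen) therefore becomes, on photoenolisation, the hexatriene C1=C8a–C4a=C4–C3=C2 with C1 and C2 as its ends.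
- Further cuts: C4a–C4 (Heck-type coupling of an aryl bromide with methyl 2-(hydroxymethyl)acrylate, which brings C4, C3, C2 and the ester) and C1–ring C (aryl Grignard addition to an aldehyde, then oxidation).
- Forward order: ring B is prepared from 2,3-dihydroxybenzaldehyde (benzylate, methylate, brominate), ring C is joined as an aroyl group, the three-carbon arm is attached and silylated, ring A is closed by light and aromatised, and the sequence ends with desilylation, ester-to-aldehyde conversion and debenzylation.
- Stereochemistry: the target has no stereocentre. The carbinol centre made on Grignard addition and the two sp3 centres of the ring-closed alcohol are transient and are erased by oxidation and aromatisation; the enol-ether geometry (E) is not carried forward.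

Key step: step 8

Remark 1: locants C1–C8a in the plan and in the Why lines are those of the target naphthalene (C1 aryl, C2 OH, C3 CHO, C7 OH, C8 OMe; ring A = C1–C4/C4a/C8a, ring B = C4a–C8a, ring C = dimethoxyphenyl); compound names use systematic locants.

Remark 2 (assumption): the formyl ester of step 6 is a keto–enol mixture and is written as the aldehyde; its silylation under amine conditions is taken to give the E enol ether, and the Z isomer would serve equally because C2 ends as an aromatic carbon.

**Route**

Step 1
Reactants: 1 2,3-dihydroxybenzaldehyde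
Product: 2 3-(benzyloxy)-2-hydroxybenzaldehyde
Conditions: NaH (2.2 equiv), DMSO, 20 °C; BnBr (1.0 equiv); aq. HCl work-up
Reagents that add atoms: benzyl bromide, BrCc1ccccc1
Why: Williamson ether synthesis on the dianion, in which the 2-phenoxide is conjugated with and chelated to the aldehyde, so the more nucleophilic 3-phenoxide should take up the single equivalent of benzyl bromide.

Step 2
Reactants: 2 3-(benzyloxy)-2-hydroxybenzaldehyde
Product: 3 3-(benzyloxy)-2-methoxybenzaldehyde
Conditions: MeI, K2CO3, DMF, 20 °C
Reagents that add atoms: iodomethane, CI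
Why: Williamson O-methylation of the remaining salicylaldehyde-type phenol under standard carbonate conditions.

Step 3
Reactants: 3 3-(benzyloxy)-2-methoxybenzaldehyde
Product: 4 3-(benzyloxy)-6-bromo-2-methoxybenzaldehyde
Conditions: NBS, DMF, 20 °C, dark
Reagents that add atoms: N-bromosuccinimide, O=C1CCC(=O)N1Br
Why: Electrophilic aromatic bromination, in which the 2-methoxy group is twisted out of conjugation by its two neighbours so that the 3-benzyloxy group directs para to C6, as is known for 2,3-dimethoxybenzaldehyde.

Step 4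
Reactants: 4 3-(benzyloxy)-6-bromo-2-methoxybenzaldehyde; 5 4-bromo-1,2-dimethoxybenzene
Product: 7 rac-[3-(benzyloxy)-6-bromo-2-methoxyphenyl](3,4-dimethoxyphenyl)methanol, via (3,4-dimethoxyphenyl)magnesium bromide 6 (not isolated)
Conditions: 5, Mg, THF, reflux; then 4, THF, 0 °C; aq. NH4Cl
Reagents that add atoms: none
Why: Grignard addition to the aldehyde, which is far faster than halogen–magnesium exchange at the aryl bromide; the new carbinol centre is racemic and is erased in step 5.

Step 5
Reactants: 7 rac-[3-(benzyloxy)-6-bromo-2-methoxyphenyl](3,4-dimethoxyphenyl)methanol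
Product: 8 [3-(benzyloxy)-6-bromo-2-methoxyphenyl](3,4-dimethoxyphenyl)methanone
Conditions: Dess–Martin periodinane, CH2Cl2, 20 °C
Reagents that add atoms: none
Why: Dess–Martin oxidation of a secondary diaryl carbinol to the diaryl ketone under neutral conditions that leave the aryl bromide and the ethers untouched.

Step 6
Reactants: 8 [3-(benzyloxy)-6-bromo-2-methoxyphenyl](3,4-dimethoxyphenyl)methanone; 9 methyl 2-(hydroxymethyl)prop-2-enoate
Product: 10 methyl 3-[4-(benzyloxy)-2-(3,4-dimethoxybenzoyl)-3-methoxyphenyl]-2-formylpropanoate (racemic keto form of a keto–enol mixture)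
Conditions: Pd(OAc)2 (5 mol %), Bu4NBr, NaHCO3, DMF, 90 °C
Reagents that add atoms: none
Why: Heck arylation of an allylic alcohol with carbonyl formation, the reaction type that converts Morita–Baylis–Hillman alcohols into 2-benzyl 3-oxo esters: aryl–palladium adds to the CH2 terminus of 9 and β-hydride elimination toward the carbinol carbon releases the enol of 10, so the C4–C3–C2 arm arrives complete and no ester enolate is generated beside the benzophenone carbonyl, where it would close to an indanol.

Step 7
Reactants: 10 methyl 3-[4-(benzyloxy)-2-(3,4-dimethoxybenzoyl)-3-methoxyphenyl]-2-formylpropanoate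
Product: 11 methyl (E)-2-[[4-(benzyloxy)-2-(3,4-dimethoxybenzoyl)-3-methoxyphenyl]methyl]-3-[(tert-butyldimethylsilyl)oxy]prop-2-enoate
Conditions: TBSCl, Et3N, DMAP (cat.), CH2Cl2, 0 → 20 °C
Reagents that add atoms: tert-butyldimethylsilyl chloride, CC(C)(C)[Si](C)(C)Cl
Why: O-silylation of the enol form of a 2-formyl ester with an amine base, which by analogy with enol sulfonylation of such esters should favour the E isomer (silyloxy trans to the ester).

Step 8
Reactants: 11 methyl (E)-2-[[4-(benzyloxy)-2-(3,4-dimethoxybenzoyl)-3-methoxyphenyl]methyl]-3-[(tert-butyldimethylsilyl)oxy]prop-2-enoate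
Product: 14 methyl 6-(benzyloxy)-3-[(tert-butyldimethylsilyl)oxy]-4-(3,4-dimethoxyphenyl)-5-methoxynaphthalene-2-carboxylate, via hydroxy-ortho-quinodimethane dienol 12 (not isolated), via ring-closed 1,2-dihydronaphthalen-1-ol 13 (not isolated)
Conditions: hν (365 nm LED), Ar-degassed PhMe (0.01 M), 20 °C; then p-TsOH·H2O (10 mol %), 20 °C
Reagents that add atoms: none
Why: Proposed new method: excitation of the benzophenone chromophore (n,π* triplet) should move a hydrogen from the doubly activated C4 methylene to the carbonyl oxygen through a six-membered transition state, and the biradical relaxes to hydroxy-ortho-quinodimethane 12, in which C1=C8a, C4a=C4 and the enol-ether bond C3=C2 form a hexatriene. Thermal disrotatory six-electron electrocyclisation joins C1 to C2 and closes the six-membered ring A, driven by the return of ring B to a benzene ring; collapse of the biradical through its C2 allylic terminus would form the same bond. Acid then ionises the tertiary, doubly benzylic C1–OH of 13 and loss of the C2 proton aromatises ring A, so the two transient stereocentres (their relative configuration fixed by the disrotatory mode) vanish and no stereocontrol is needed. The closest known reaction types are the photoenolisation of ortho-alkyl benzophenones used in photoenolisation/Diels–Alder sequences and the thermal electrocyclisation of vinyl-ortho-quinodimethanes to 1,2-dihydronaphthalenes; their combination on an enol-ether arm has not been shown. The step needs C1–C2 closure to win over hydrogen return and over four-electron closure to a benzocyclobutenol: dienol isomers with the arm turned outward or the hydroxyl turned inward revert to 11 and are excited again, and a benzocyclobutenol would reopen on warming. The 365 nm light is absorbed by the aryl ketone but not by the silyloxyacrylate, and oxygen is excluded because it intercepts the biradical and the dienol.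

Step 9
Reactants: 14 methyl 6-(benzyloxy)-3-[(tert-butyldimethylsilyl)oxy]-4-(3,4-dimethoxyphenyl)-5-methoxynaphthalene-2-carboxylate
Product: 15 methyl 6-(benzyloxy)-4-(3,4-dimethoxyphenyl)-3-hydroxy-5-methoxynaphthalene-2-carboxylate
Conditions: Bu4NF, AcOH, THF, 0 °C
Reagents that add atoms: none
Why: Fluoride-induced cleavage of an aryl silyl ether (Si–F bond formation), buffered with acetic acid so that the methyl ester is not attacked.

Step 10
Reactants: 15 methyl 6-(benzyloxy)-4-(3,4-dimethoxyphenyl)-3-hydroxy-5-methoxynaphthalene-2-carboxylate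
Product: 16 7-(benzyloxy)-1-(3,4-dimethoxyphenyl)-3-(hydroxymethyl)-8-methoxynaphthalen-2-ol
Conditions: iBu2AlH (DIBAL-H, 4 equiv), CH2Cl2, −78 → 0 °C; then H2O
Reagents that add atoms: none
Why: Hydride reduction of the ester to the primary alcohol by excess iBu2AlH after deprotonation of the phenol, with the aryl ethers inert.

Step 11
Reactants: 16 7-(benzyloxy)-1-(3,4-dimethoxyphenyl)-3-(hydroxymethyl)-8-methoxynaphthalen-2-ol
Product: 17 6-(benzyloxy)-4-(3,4-dimethoxyphenyl)-3-hydroxy-5-methoxynaphthalene-2-carbaldehyde
Conditions: MnO2 (activated, excess), CH2Cl2, 20 °C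
Reagents that add atoms: none
Why: Selective MnO2 oxidation of a benzylic (ortho-hydroxybenzyl) alcohol to the aldehyde, which is stabilised by the hydrogen bond to the C2 hydroxyl and is not oxidised further.

Step 12
Reactants: 17 6-(benzyloxy)-4-(3,4-dimethoxyphenyl)-3-hydroxy-5-methoxynaphthalene-2-carbaldehyde
Product: 18 vitrofolal B, 4-(3,4-dimethoxyphenyl)-3,6-dihydroxy-5-methoxynaphthalene-2-carbaldehyde
Conditions: BCl3 (3 equiv), C6HMe5 (5 equiv), CH2Cl2, −78 °C; then H2O
Reagents that add atoms: none
Why: Lewis-acid debenzylation with BCl3 and pentamethylbenzene as a non-basic benzyl cation trap (Friedel–Crafts capture), which at −78 °C should cleave the aryl benzyl ether while leaving the aryl methyl ethers and the aldehyde intact.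

**Compound list**

1 | 2,3-dihydroxybenzaldehyde | O=Cc1cccc(O)c1O | starting material
2 | 3-(benzyloxy)-2-hydroxybenzaldehyde | O=Cc1cccc(OCc2ccccc2)c1O | intermediate
3 | 3-(benzyloxy)-2-methoxybenzaldehyde | COc1c(C=O)cccc1OCc1ccccc1 | intermediate
4 | 3-(benzyloxy)-6-bromo-2-methoxybenzaldehyde | COc1c(C=O)c(Br)ccc1OCc1ccccc1 | intermediate
5 | 4-bromo-1,2-dimethoxybenzene | COc1ccc(Br)cc1OC | starting material
6 | (3,4-dimethoxyphenyl)magnesium bromide (formed in the flask, not isolated) | COc1ccc([Mg]Br)cc1OC | intermediate
7 | rac-[3-(benzyloxy)-6-bromo-2-methoxyphenyl](3,4-dimethoxyphenyl)methanol | COc1ccc(C(O)c2c(Br)ccc(OCc3ccccc3)c2OC)cc1OC | intermediate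
8 | [3-(benzyloxy)-6-bromo-2-methoxyphenyl](3,4-dimethoxyphenyl)methanone | COc1ccc(C(=O)c2c(Br)ccc(OCc3ccccc3)c2OC)cc1OC | intermediate
9 | methyl 2-(hydroxymethyl)prop-2-enoate | C=C(CO)C(=O)OC | starting material
10 | methyl 3-[4-(benzyloxy)-2-(3,4-dimethoxybenzoyl)-3-methoxyphenyl]-2-formylpropanoate (racemic, in equilibrium with its enol) | COC(=O)C(C=O)Cc1ccc(OCc2ccccc2)c(OC)c1C(=O)c1ccc(OC)c(OC)c1 | intermediate
11 | methyl (E)-2-[[4-(benzyloxy)-2-(3,4-dimethoxybenzoyl)-3-methoxyphenyl]methyl]-3-[(tert-butyldimethylsilyl)oxy]prop-2-enoate | COC(=O)/C(Cc1ccc(OCc2ccccc2)c(OC)c1C(=O)c1ccc(OC)c(OC)c1)=C/O[Si](C)(C)C(C)(C)C | intermediate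
12 | hydroxy-ortho-quinodimethane dienol, methyl (E)-2-[[4-(benzyloxy)-6-[(3,4-dimethoxyphenyl)(hydroxy)methylidene]-5-methoxycyclohexa-2,4-dien-1-ylidene]methyl]-3-[(tert-butyldimethylsilyl)oxy]prop-2-enoate, arm inward and hydroxyl outward (not isolated) | COC(=O)/C(=C/O[Si](C)(C)C(C)(C)C)/C=C1/C=CC(OCc2ccccc2)=C(OC)/C1=C(\O)c1ccc(OC)c(OC)c1 | intermediate
13 | methyl 6-(benzyloxy)-3-[(tert-butyldimethylsilyl)oxy]-4-(3,4-dimethoxyphenyl)-4-hydroxy-5-methoxy-3,4-dihydronaphthalene-2-carboxylate, racemic, hydroxyl trans to silyloxy as the disrotatory mode predicts, one enantiomer drawn (not isolated) | COC(=O)C1=Cc2ccc(OCc3ccccc3)c(OC)c2[C@@](O)(c2ccc(OC)c(OC)c2)[C@H]1O[Si](C)(C)C(C)(C)C | intermediate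
14 | methyl 6-(benzyloxy)-3-[(tert-butyldimethylsilyl)oxy]-4-(3,4-dimethoxyphenyl)-5-methoxynaphthalene-2-carboxylate | COC(=O)c1cc2ccc(OCc3ccccc3)c(OC)c2c(-c2ccc(OC)c(OC)c2)c1O[Si](C)(C)C(C)(C)C | intermediate
15 | methyl 6-(benzyloxy)-4-(3,4-dimethoxyphenyl)-3-hydroxy-5-methoxynaphthalene-2-carboxylate | COC(=O)c1cc2ccc(OCc3ccccc3)c(OC)c2c(-c2ccc(OC)c(OC)c2)c1O | intermediate
16 | 7-(benzyloxy)-1-(3,4-dimethoxyphenyl)-3-(hydroxymethyl)-8-methoxynaphthalen-2-ol | OCc1cc2ccc(OCc3ccccc3)c(OC)c2c(-c2ccc(OC)c(OC)c2)c1O | intermediate
17 | 6-(benzyloxy)-4-(3,4-dimethoxyphenyl)-3-hydroxy-5-methoxynaphthalene-2-carbaldehyde | O=Cc1cc2ccc(OCc3ccccc3)c(OC)c2c(-c2ccc(OC)c(OC)c2)c1O | intermediate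
18 | vitrofolal B, 4-(3,4-dimethoxyphenyl)-3,6-dihydroxy-5-methoxynaphthalene-2-carbaldehyde | COc1ccc(-c2c(O)c(C=O)cc3ccc(O)c(OC)c23)cc1OC | target

**Summary**

Total step count: 12. Longest linear sequence: 12 steps (1 → 18).

**Steps most likely to fail**

Step 8. Hydrogen return to the ketone may outrun ring closure, so that light is consumed without conversion. The dienol may instead close through C4 to a benzocyclobutenol, the excited ketone may add to the enol-ether double bond (oxetane formation), or the silyl enol ether may hydrolyse before it cyclises. The fallback uses known chemistry and forms the same C1–C2 bond by umpolung. It sets out from bromo ketone 8. A Heck reaction with allyl alcohol (Pd(OAc)2, Bu4NCl, NaHCO3, DMF, 80 °C) should give 3-[4-(benzyloxy)-2-(3,4-dimethoxybenzoyl)-3-methoxyphenyl]propanal F1. An intramolecular crossed benzoin reaction catalysed by an N-heterocyclic carbene (triazolium salt, DBU, THF) would then join the aldehyde carbon (C2) to the ketone carbon (C1) and give racemic 7-(benzyloxy)-1-(3,4-dimethoxyphenyl)-1-hydroxy-8-methoxy-3,4-dihydronaphthalen-2(1H)-one F2. Claisen formylation at C3, the only enolisable position (HCO2Et, NaH, THF), should give 6-(benzyloxy)-4-(3,4-dimethoxyphenyl)-3,4-dihydroxy-5-methoxy-1,4-dihydronaphthalene-2-carbaldehyde F3, the enol form of the 3-formyl ketone. p-TsOH in warm toluene then removes water across C1 and C4, and the route is rejoined at aldehyde 17, one step before the target.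

Step 6. β-Hydride elimination may go toward the benzylic CH2 and give the 2-(hydroxymethyl)cinnamate, or the formyl group may be lost from the product by base-induced retro-Claisen cleavage at 90 °C. The fallback builds the arm stepwise from 8. A Heck reaction with methyl acrylate (Pd(OAc)2, P(o-tol)3, Et3N, DMF, 100 °C) should give methyl (E)-3-[4-(benzyloxy)-2-(3,4-dimethoxybenzoyl)-3-methoxyphenyl]prop-2-enoate F4. Hydrogenation of the alkene over Pd/C poisoned with Ph2S (H2, EtOAc) spares the benzyl ether and the aryl ketone and gives methyl 3-[4-(benzyloxy)-2-(3,4-dimethoxybenzoyl)-3-methoxyphenyl]propanoate F5. A copper hydride such as [(Ph3P)CuH]6 is avoided here because its enolate would close onto the ketone. Aminomethylenation with neat tert-butoxybis(dimethylamino)methane (Bredereck's reagent, 110 °C), whose irreversible condensation should drain any reversibly formed aldol adduct, gives methyl (E)-2-[[4-(benzyloxy)-2-(3,4-dimethoxybenzoyl)-3-methoxyphenyl]methyl]-3-(dimethylamino)prop-2-enoate F6. Hydrolysis with aqueous HCl in THF returns to formyl ester 10.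

Step 12. A methyl ether may be cleaved alongside the benzyl ether, most plausibly the C8 methoxy group through a cyclic borate with the freed C7 oxygen. Debenzylation may also stall because the chelating hydroxy aldehyde ties up BCl3. The fallback moves the deprotection ahead of the redox steps, starting from ester 15. Hydrogenolysis (H2, Pd/C, EtOAc), carried out before any aldehyde is present, should give methyl 4-(3,4-dimethoxyphenyl)-3,6-dihydroxy-5-methoxynaphthalene-2-carboxylate F7. Reduction with iBu2AlH gives 1-(3,4-dimethoxyphenyl)-3-(hydroxymethyl)-8-methoxynaphthalene-2,7-diol F8, and selective benzylic oxidation with MnO2 leads directly to target 18.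

**Further compounds**

F1 | step 8 | 3-[4-(benzyloxy)-2-(3,4-dimethoxybenzoyl)-3-methoxyphenyl]propanal | O=CCCc1ccc(OCc2ccccc2)c(OC)c1C(=O)c1ccc(OC)c(OC)c1
F2 | step 8 | 7-(benzyloxy)-1-(3,4-dimethoxyphenyl)-1-hydroxy-8-methoxy-3,4-dihydronaphthalen-2(1H)-one (racemic) | COc1ccc(C2(O)C(=O)CCc3ccc(OCc4ccccc4)c(OC)c32)cc1OC
F3 | step 8 | 6-(benzyloxy)-4-(3,4-dimethoxyphenyl)-3,4-dihydroxy-5-methoxy-1,4-dihydronaphthalene-2-carbaldehyde (racemic) | O=CC1=C(O)C(O)(c2ccc(OC)c(OC)c2)c2c(OC)c(OCc3ccccc3)ccc2C1
F4 | step 6 | methyl (E)-3-[4-(benzyloxy)-2-(3,4-dimethoxybenzoyl)-3-methoxyphenyl]prop-2-enoate | COC(=O)/C=C/c1ccc(OCc2ccccc2)c(OC)c1C(=O)c1ccc(OC)c(OC)c1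
F5 | step 6 | methyl 3-[4-(benzyloxy)-2-(3,4-dimethoxybenzoyl)-3-methoxyphenyl]propanoate | COC(=O)CCc1ccc(OCc2ccccc2)c(OC)c1C(=O)c1ccc(OC)c(OC)c1
F6 | step 6 | methyl (E)-2-[[4-(benzyloxy)-2-(3,4-dimethoxybenzoyl)-3-methoxyphenyl]methyl]-3-(dimethylamino)prop-2-enoate | COC(=O)/C(Cc1ccc(OCc2ccccc2)c(OC)c1C(=O)c1ccc(OC)c(OC)c1)=C/N(C)C
F7 | step 12 | methyl 4-(3,4-dimethoxyphenyl)-3,6-dihydroxy-5-methoxynaphthalene-2-carboxylate | COC(=O)c1cc2ccc(O)c(OC)c2c(-c2ccc(OC)c(OC)c2)c1O
F8 | step 12 | 1-(3,4-dimethoxyphenyl)-3-(hydroxymethyl)-8-methoxynaphthalene-2,7-diol | OCc1cc2ccc(O)c(OC)c2c(-c2ccc(OC)c(OC)c2)c1O
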